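The five-membered lactone of the target (O1, C2(=O), C3, C4–Br, C5) hides a four-carbon ring: remove O1, join C2 to C5, and a 4-hydroxycyclobut-2-enone appears. The route rests on that O1–C2 disconnection. Oxidative ring expansion of the cyclobutenol that carries the silyloxybutyl chain, the bromine and a diiodomethyl group breaks the strained carbonyl–carbinol bond, forms the lactone and gives the exocyclic diiodomethylene in one operation. Palladium-catalysed removal of the less hindered iodine then leaves the E iodide. The R carbinol centre is set early by asymmetric ynone reduction and is kept away from strongly acidic media.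

Key step: step 8

Abbreviation: TBSO = tert-butyldimethylsilyloxy.
Assumption: Alpine-Borane made from enantiopure (+)-α-pinene gives 4 in high enantiomeric purity; 14 is carried as the mixture of both epimers at the ring carbinol carbon, a centre that step 8 removes.

Step 1
Reactants: 1 hex-1-yn-3-ol (racemic)
Product: 2 hex-1-yn-3-one
Conditions: CrO3, H2SO4, H2O, acetone, 0 °C
Reagents that add atoms: none
Why: Jones oxidation of a secondary propargylic alcohol is fast at 0 °C and stops at the ynone, since the terminal alkyne is inert to chromic acid.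

Step 2
Reactants: 2 hex-1-yn-3-one
Product: 4 (R)-hex-1-yn-3-ol, via borinate ester 3 (not isolated)
Conditions: (R)-Alpine-Borane [B-isopinocampheyl-9-BBN from (+)-α-pinene], THF, rt; then CH3CHO; then HOCH2CH2NH2, Et2O
Reagents that add atoms: none
Why: Midland Alpine-Borane reduction delivers the pinanyl hydride through a boat-like six-membered transition state that places the slim ethynyl group beside the pinane methyl, so the reagent made from (+)-α-pinene should give the R propargylic alcohol, as established for homologous 1-alkyn-3-ones, and ethanolamine then releases the alcohol from the borinate.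

Step 3
Reactants: 4 (R)-hex-1-yn-3-ol
Product: 5 (R)-tert-butyl(hex-1-yn-3-yloxy)dimethylsilane
Conditions: TBSCl, imidazole, DMF, rt
Reagents that add atoms: tert-butyldimethylsilyl chloride, CC(C)(C)[Si](C)(C)Cl
Why: Imidazole-assisted silylation of a secondary alcohol does not touch the stereocentre and gives an ether that should withstand the zinc, silver, carbenoid and radical steps and that later screens the neighbouring ring carbonyl.

Step 4
Reactants: 5 (R)-tert-butyl(hex-1-yn-3-yloxy)dimethylsilane; 6 trichloroacetyl chloride
Product: 8 4,4-dichloro-3-[(1R)-1-(TBSO)butyl]cyclobut-2-en-1-one, via dichloroketene 7 (not isolated)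
Conditions: Zn–Cu couple, Et2O/DME, rt, slow addition of 6
Reagents that add atoms: none
Why: Zinc dechlorination of 6 gives dichloroketene, whose [2+2] cycloaddition with a terminal alkyne bonds the ketene carbonyl carbon to the unsubstituted alkyne carbon, so the CCl2 group ends up beside the substituted ring carbon, while DME complexes ZnCl2 and so suppresses silyl ether cleavage and chlorine migration.

Step 5
Reactants: 8 4,4-dichloro-3-[(1R)-1-(TBSO)butyl]cyclobut-2-en-1-one
Product: 9 3-[(1R)-1-(TBSO)butyl]cyclobut-3-ene-1,2-dione
Conditions: Ag2CO3, acetone/H2O, rt, dark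
Reagents that add atoms: water, O
Why: Silver-assisted hydrolysis of the geminal dichloride (the change usually forced with concentrated H2SO4) should proceed under buffered conditions because chloride loss gives a cyclobutenyl cation stabilised as a two-π-electron ring, which water captures at the chlorine-bearing carbon before the second chloride leaves, and these conditions spare the silyl ether and the carbinol stereocentre that hot strong acid would put at risk.

Step 6
Reactants: 9 3-[(1R)-1-(TBSO)butyl]cyclobut-3-ene-1,2-dione
Product: 11 3-bromo-4-[(1R)-1-(TBSO)butyl]cyclobut-3-ene-1,2-dione, via ring dibromide 10 (not isolated)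
Conditions: Br2, CH2Cl2, 0 °C to rt, dark; then 2,6-lutidine, 0 °C
Reagents that add atoms: bromine, BrBr
Why: Bromination by addition–elimination, known for the vinylic CH of 3-arylcyclobutenediones: Br2 adds across the electron-poor ring alkene and the dibromide loses HBr through the only ring hydrogen, which is α to a carbonyl, so the double bond returns with bromine on the former CH carbon, while the hindered base takes up HBr before it can cleave the silyl ether.

Step 7
Reactants: 11 3-bromo-4-[(1R)-1-(TBSO)butyl]cyclobut-3-ene-1,2-dione; 12 diiodomethane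
Product: 14 3-bromo-4-(diiodomethyl)-4-hydroxy-2-[(1R)-1-(TBSO)butyl]cyclobut-2-en-1-one (both ring-carbinol epimers), via diiodomethyllithium 13 (not isolated)
Conditions: 12, LiN(SiMe3)2, THF/Et2O, −90 °C; then 11, −90 °C; AcOH quench at −90 °C
Reagents that add atoms: none
Why: 1,2-Addition of a lithium carbenoid to a ketone: diiodomethyllithium, made by deprotonating 12, should attack the carbonyl flanked by C–Br, which is the less screened and the more electrophilic of the two because the other one is shielded by the branched silyloxybutyl carbon and is conjugated with the bromine lone pairs through the ring alkene, the hard lithium reagent at −90 °C favours carbonyl addition over displacement of bromide, the cold acidic quench keeps the β-iodo alkoxide from closing to an epoxide, and the new carbinol centre forms without control, which does not matter because step 8 removes it.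

Step 8
Reactants: 14 3-bromo-4-(diiodomethyl)-4-hydroxy-2-[(1R)-1-(TBSO)butyl]cyclobut-2-en-1-one
Product: 16 4-bromo-3-[(1R)-1-(TBSO)butyl]-5-(diiodomethylidene)furan-2(5H)-one, via tertiary hypoiodite 15 (not isolated)
Conditions: PhI(OAc)2, I2, CH2Cl2, visible light, rt
Reagents that add atoms: none
Why: Acetyl hypoiodite formed from PhI(OAc)2 and I2 turns the tertiary hydroxyl of 14 into the O–I compound 15, and light homolyses it to an oxygen-centred radical that opens the four-membered ring by β-scission of the C4–C1 bond, since this relieves ring strain and produces an acyl radical rather than a vinyl or a diiodomethyl radical. Because the bromoalkene is still cis-locked, the acyl carbon sits next to the newly formed ketone oxygen and bonds to it (the new O1–C2 bond), the C5 radical is then oxidised or iodinated, and loss of HI from C5–CHI2 installs the exocyclic diiodomethylene. The closest known reaction type is the oxidative rearrangement of 4-hydroxycyclobut-2-enones to 5-ylidenefuran-2(5H)-ones brought about by Pb(OAc)4 or HgO/I2, here run with a trivalent iodine oxidant. The furanone ring closes 5-endo-trig when counted at the ketone C=O attacked on oxygen by the acyl radical, or 5-exo-trig when counted as O-acylation by an acyl iodide. No stereocentre is formed, the ring carbinol centre disappears and the tetrasubstituted C3=C4 geometry is inherited from the cyclobutene. The selectivity needed is ring opening at the carbonyl side in preference to expulsion of the CHI2 radical, which strain release secures, together with a single site for radical generation, which the silyl ether on the side-chain oxygen secures.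

Step 9
Reactants: 16 4-bromo-3-[(1R)-1-(TBSO)butyl]-5-(diiodomethylidene)furan-2(5H)-one
Product: 17 (5E)-4-bromo-3-[(1R)-1-(TBSO)butyl]-5-(iodomethylidene)furan-2(5H)-one
Conditions: Pd(PPh3)4 (5 mol%), Bu3SnH (1.05 equiv, slow addition), toluene, 0 °C to rt, dark
Reagents that add atoms: none
Why: Palladium-catalysed hydrogenolysis of a 1,1-dihaloalkene with Bu3SnH: zerovalent palladium should insert into the exposed C–I bond on the ring-oxygen side much faster than into the iodine crowded by the C4 bromine or into the stronger C–Br bond, and the tin hydride then replaces palladium by hydrogen with retention, so the remaining iodine lies cis to C4, which is the E geometry of the target.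

Step 10
Reactants: 17 (5E)-4-bromo-3-[(1R)-1-(TBSO)butyl]-5-(iodomethylidene)furan-2(5H)-one
Product: 18 (5E)-4-bromo-3-[(1R)-1-hydroxybutyl]-5-(iodomethylidene)furan-2(5H)-one (target)
Conditions: HF·pyridine, THF, 0 °C to rt
Reagents that add atoms: none
Why: Fluoride-mediated desilylation under acidic, non-nucleophilic conditions should free the secondary alcohol without opening the enol lactone, displacing the vinylic halogens or isomerising the iodoalkene, and the carbinol stereocentre is not involved.

Compound list
1 | hex-1-yn-3-ol (racemic) | CCCC(O)C#C | starting material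
2 | hex-1-yn-3-one | CCCC(=O)C#C | intermediate
3 | (R)-hex-1-yn-3-yl 9-borabicyclo[3.3.1]nonan-9-yl ether (borinate ester, formed in situ) | CCC[C@@H](OB1C2CCCC1CCC2)C#C | intermediate
4 | (R)-hex-1-yn-3-ol | CCC[C@@H](O)C#C | intermediate
5 | (R)-tert-butyl(hex-1-yn-3-yloxy)dimethylsilane | CCC[C@@H](O[Si](C)(C)C(C)(C)C)C#C | intermediate
6 | trichloroacetyl chloride | ClC(Cl)(Cl)C(Cl)=O | starting material
7 | dichloroketene (formed in situ) | ClC(Cl)=C=O | intermediate
8 | 4,4-dichloro-3-[(1R)-1-(TBSO)butyl]cyclobut-2-en-1-one | CCC[C@@H](O[Si](C)(C)C(C)(C)C)C1=CC(=O)C1(Cl)Cl | intermediate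
9 | 3-[(1R)-1-(TBSO)butyl]cyclobut-3-ene-1,2-dione | CCC[C@@H](O[Si](C)(C)C(C)(C)C)C1=CC(=O)C1=O | intermediate
10 | 3,4-dibromo-3-[(1R)-1-(TBSO)butyl]cyclobutane-1,2-dione (ring dibromide, formed in situ, ring epimers) | CCC[C@@H](O[Si](C)(C)C(C)(C)C)C1(Br)C(Br)C(=O)C1=O | intermediate
11 | 3-bromo-4-[(1R)-1-(TBSO)butyl]cyclobut-3-ene-1,2-dione | CCC[C@@H](O[Si](C)(C)C(C)(C)C)C1=C(Br)C(=O)C1=O | intermediate
12 | diiodomethane | ICI | starting material
13 | diiodomethyllithium (formed in situ) | [Li]C(I)I | intermediate
14 | 3-bromo-4-(diiodomethyl)-4-hydroxy-2-[(1R)-1-(TBSO)butyl]cyclobut-2-en-1-one (both epimers at C4) | CCC[C@@H](O[Si](C)(C)C(C)(C)C)C1=C(Br)C(O)(C(I)I)C1=O | intermediate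
15 | 3-bromo-4-(diiodomethyl)-4-(iodooxy)-2-[(1R)-1-(TBSO)butyl]cyclobut-2-en-1-one (tertiary hypoiodite, formed in situ) | CCC[C@@H](O[Si](C)(C)C(C)(C)C)C1=C(Br)C(OI)(C(I)I)C1=O | intermediate
16 | 4-bromo-3-[(1R)-1-(TBSO)butyl]-5-(diiodomethylidene)furan-2(5H)-one | CCC[C@@H](O[Si](C)(C)C(C)(C)C)C1=C(Br)C(=C(I)I)OC1=O | intermediate
17 | (5E)-4-bromo-3-[(1R)-1-(TBSO)butyl]-5-(iodomethylidene)furan-2(5H)-one | CCC[C@@H](O[Si](C)(C)C(C)(C)C)C1=C(Br)/C(=C\I)OC1=O | intermediate
18 | (5E)-4-bromo-3-[(1R)-1-hydroxybutyl]-5-(iodomethylidene)furan-2(5H)-one | CCC[C@@H](O)C1=C(Br)/C(=C\I)OC1=O | target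

Total step count: 10. Longest linear sequence: 10 steps (1 to 18); 6 and 12 are purchased.

Steps most likely to fail

Step 8 is the riskiest. The oxygen radical may fragment toward the diiodomethyl radical instead of opening the ring, or the C–I bonds may be cleaved by light and iodine radicals before the ring expansion is complete. The fallback replaces the radical ring expansion by a pericyclic one followed by a separate dehydrogenation. Setting out from 14, heating in toluene at about 100 °C opens the four-membered ring by conrotatory electrocyclic opening to a hydroxy-substituted vinylketene. The hydroxyl then adds to the ketene to give 4-bromo-3-[(1R)-1-(TBSO)butyl]-5-(diiodomethyl)furan-2(5H)-one F1, the known thermal route from 4-hydroxycyclobutenones to butenolides. Radical bromination of the doubly activated C5–H with NBS gives 4,5-dibromo-3-[(1R)-1-(TBSO)butyl]-5-(diiodomethyl)furan-2(5H)-one F2. 2,6-Lutidine then removes HBr across C5 and the diiodomethyl carbon, which brings the route back at 16.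

Step 7 is next. The carbenoid may add to the bromine-bearing ring carbon and expel bromide, or it may add to the carbonyl next to the side chain. The fallback carries the vinylic position as an ether during C–C bond formation and restores bromine afterwards. Setting out from 11, methanol and 2,6-lutidine exchange the bromine for methoxy to give 3-methoxy-4-[(1R)-1-(TBSO)butyl]cyclobut-3-ene-1,2-dione F3. Diiodomethyllithium 13 then adds to the carbonyl beside the alkoxy-bearing carbon, the established preference of 3-alkoxycyclobutenediones, with no leaving group good enough to be displaced. This gives 4-(diiodomethyl)-4-hydroxy-3-methoxy-2-[(1R)-1-(TBSO)butyl]cyclobut-2-en-1-one F4. The ring expansion of step 8, through the hypoiodite 4-(diiodomethyl)-4-(iodooxy)-3-methoxy-2-[(1R)-1-(TBSO)butyl]cyclobut-2-en-1-one F5, gives the methyl tetronate 5-(diiodomethylidene)-4-methoxy-3-[(1R)-1-(TBSO)butyl]furan-2(5H)-one F6. LiCl in DMF removes the O-methyl group to give the tetronic acid 5-(diiodomethylidene)-4-hydroxy-3-[(1R)-1-(TBSO)butyl]furan-2(5H)-one F7. Oxalyl bromide with catalytic DMF converts this vinylogous acid into the bromide, rejoining the route at 16.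

Step 5 is third. Water may capture the ring cation at the hydrogen-bearing end, which leads to a hydroxy chloroenone instead of the dione, or ionisation may be slow enough that forcing conditions strip the silyl ether. The fallback makes the outcome independent of where water attacks. Setting out from 8, bromine adds to the enone to give 2,3-dibromo-4,4-dichloro-3-[(1R)-1-(TBSO)butyl]cyclobutan-1-one F8. Et3N removes HBr from it to give 2-bromo-4,4-dichloro-3-[(1R)-1-(TBSO)butyl]cyclobut-2-en-1-one F9 (α-bromination of an enone). Both ends of the allyl-type cation now carry a halogen, so exhaustive hydrolysis with Ag2CO3 in aqueous acetone can only converge on the vinylogous acid 3-hydroxy-4-[(1R)-1-(TBSO)butyl]cyclobut-3-ene-1,2-dione F10. Oxalyl bromide with catalytic DMF then gives 11 directly, so that step 6 is bypassed as well.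

Further compounds
F1 | step 8 | 4-bromo-3-[(1R)-1-(TBSO)butyl]-5-(diiodomethyl)furan-2(5H)-one (both C5 epimers) | CCC[C@@H](O[Si](C)(C)C(C)(C)C)C1=C(Br)C(C(I)I)OC1=O
F2 | step 8 | 4,5-dibromo-3-[(1R)-1-(TBSO)butyl]-5-(diiodomethyl)furan-2(5H)-one (both C5 epimers) | CCC[C@@H](O[Si](C)(C)C(C)(C)C)C1=C(Br)C(Br)(C(I)I)OC1=O
F3 | step 7 | 3-methoxy-4-[(1R)-1-(TBSO)butyl]cyclobut-3-ene-1,2-dione | CCC[C@@H](O[Si](C)(C)C(C)(C)C)C1=C(OC)C(=O)C1=O
F4 | step 7 | 4-(diiodomethyl)-4-hydroxy-3-methoxy-2-[(1R)-1-(TBSO)butyl]cyclobut-2-en-1-one (both C4 epimers) | CCC[C@@H](O[Si](C)(C)C(C)(C)C)C1=C(OC)C(O)(C(I)I)C1=O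
F5 | step 7 | 4-(diiodomethyl)-4-(iodooxy)-3-methoxy-2-[(1R)-1-(TBSO)butyl]cyclobut-2-en-1-one | CCC[C@@H](O[Si](C)(C)C(C)(C)C)C1=C(OC)C(OI)(C(I)I)C1=O
F6 | step 7 | 5-(diiodomethylidene)-4-methoxy-3-[(1R)-1-(TBSO)butyl]furan-2(5H)-one | CCC[C@@H](O[Si](C)(C)C(C)(C)C)C1=C(OC)C(=C(I)I)OC1=O
F7 | step 7 | 5-(diiodomethylidene)-4-hydroxy-3-[(1R)-1-(TBSO)butyl]furan-2(5H)-one | CCC[C@@H](O[Si](C)(C)C(C)(C)C)C1=C(O)C(=C(I)I)OC1=O
F8 | step 5 | 2,3-dibromo-4,4-dichloro-3-[(1R)-1-(TBSO)butyl]cyclobutan-1-one (ring epimers) | CCC[C@@H](O[Si](C)(C)C(C)(C)C)C1(Br)C(Br)C(=O)C1(Cl)Cl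
F9 | step 5 | 2-bromo-4,4-dichloro-3-[(1R)-1-(TBSO)butyl]cyclobut-2-en-1-one | CCC[C@@H](O[Si](C)(C)C(C)(C)C)C1=C(Br)C(=O)C1(Cl)Cl
F10 | step 5 | 3-hydroxy-4-[(1R)-1-(TBSO)butyl]cyclobut-3-ene-1,2-dione | CCC[C@@H](O[Si](C)(C)C(C)(C)C)C1=C(O)C(=O)C1=O
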